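The cyclohexane ring is disconnected at C8–C9 and C6–C7 (elemane numbering). The key step exploits its cis,cis 1,3-dioxygenated C6–C7–C8 triad: an alkenylboronate 1,2-metallate shift triggered by a tethered oxocarbenium ion. The precursor is an open chain that carries the C10/C5 dyad (from an enantioselective Ireland–Claisen rearrangement), a C9–lithium and a C6 acetal, joined to a (Z)-dienylboronate as the ate complex. On acetal ionisation C6 attacks C7 while C9 migrates from boron to C8: one operation closes the ring, forms both bonds and sets C6, C7 and C8; the C8–B bond becomes the 8-oxygen and the leftover acetal ether protects O6.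

Key step: step 13

Remark (numbering): C10 = quaternary ring carbon (methyl C14, vinyl C1=C2), C9 = ring CH2, C8 = O-acyl carbon, C7 = carbon bearing C11(=C13)–C12, C6 = carbinol carbon, C5 = carbon bearing C4(=C3)–C15. β is the ring face of the C10 methyl; the target is 5α-side chain, 6β-OH, 7β-side chain, 8β-O, 10α-vinyl.

Assumption 1: the (R,R)-bromoborane is taken to give the (2R,3S)-acid in step 6; its sense of induction with this Z(O)-boron dienolate has to be checked on the first run, and the (S,S)-reagent is used if it is opposite.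

Assumption 2: the free γ-hydroxy acid is taken to be isolable at pH 5–7 without closing to the 6,12-lactone.

Step 1
Reactants: 1 4-methyl hydrogen itaconate
Product: 3 methyl 3-(hydroxymethyl)but-3-enoate, via mixed carbonic anhydride 2 (not isolated)
Conditions: iBuOCOCl, N-methylmorpholine, THF, −15 °C; then NaBH4, H2O, 0 °C
Reagents that add atoms: none
Why: Mixed-anhydride/borohydride reduction takes the free acrylic acid to the allylic alcohol and leaves the methyl ester and the alkene untouched.

Step 2
Reactants: 3 methyl 3-(hydroxymethyl)but-3-enoate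
Product: 4 methyl 3-{[(tert-butyldimethylsilyl)oxy]methyl}but-3-enoate
Conditions: TBSCl, imidazole, DMF, 0 °C → rt
Reagents that add atoms: tert-butyldimethylsilyl chloride, CC(C)(C)[Si](C)(C)Cl
Why: Standard silylation of a primary allylic alcohol.

Step 3
Reactants: 4 methyl 3-{[(tert-butyldimethylsilyl)oxy]methyl}but-3-enoate
Product: 5 3-{[(tert-butyldimethylsilyl)oxy]methyl}but-3-enoic acid
Conditions: LiOH·H2O, THF/H2O, 0 °C; then 1 M HCl to pH 4
Reagents that add atoms: lithium hydroxide, [Li+].[OH-]
Why: Saponification at 0 °C should be faster than α-deprotonation, so the alkene stays out of conjugation.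

Step 4
Reactants: 5 silyloxymethyl butenoic acid; 6 2-methyl-2-vinyloxirane (racemic)
Product: 7 (2E)-4-hydroxy-3-methylbut-2-en-1-yl 3-{[(tert-butyldimethylsilyl)oxy]methyl}but-3-enoate
Conditions: Pd(PPh3)4 (2 mol %), THF, 0 °C → rt
Reagents that add atoms: none
Why: Tsuji–Trost 1,4-addition: zerovalent palladium opens the vinyl epoxide to a π-allyl alkoxide that deprotonates 5, and the carboxylate attacks the unsubstituted allyl terminus to give the more stable (E)-primary allylic ester.

Step 5
Reactants: 7 hydroxy allylic ester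
Product: 8 (2E)-4-chloro-3-methylbut-2-en-1-yl 3-{[(tert-butyldimethylsilyl)oxy]methyl}but-3-enoate
Conditions: PPh3, hexachloroacetone, CH2Cl2, −20 → 0 °C
Reagents that add atoms: hexachloroacetone, ClC(Cl)(Cl)C(=O)C(Cl)(Cl)Cl
Why: Appel-type SN2 chlorination of the primary allylic alcohol through its alkoxyphosphonium salt, without allylic transposition at low temperature.

Step 6
Reactants: 8 chloro allylic ester
Product: 10 (2R,3S)-2-(3-{[tert-butyl(dimethyl)silyl]oxy}prop-1-en-2-yl)-3-(chloromethyl)-3-methylpent-4-enoic acid, via boron ketene acetal 9 (not isolated)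
Conditions: (R,R)-2-bromo-1,3-bis{[3,5-bis(trifluoromethyl)phenyl]sulfonyl}-4,5-diphenyl-1,3,2-diazaborolidine (1.2 equiv), iPr2NEt, CH2Cl2, −78 °C; then −20 °C → rt; aqueous work-up
Reagents that add atoms: none
Why: Enantioselective Ireland–Claisen rearrangement: soft enolisation should give the Z(O)-boron ketene acetal 9 (alkenyl group cis to O–B), whose chair [3,3] shift with the (E)-alkene (CH2Cl and the enolate alkenyl group both equatorial) sets quaternary C10 and C5 in the required relative sense while the C2-symmetric sulfonamide ligand selects the enolate face.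

Step 7
Reactants: 10 (2R,3S)-acid
Product: 11 (2R,3S)-2-(3-{[tert-butyl(dimethyl)silyl]oxy}prop-1-en-2-yl)-3-(chloromethyl)-3-methylpent-4-en-1-ol
Conditions: LiAlH4, Et2O, 0 °C
Reagents that add atoms: none
Why: LiAlH4 reduces the acid to the primary alcohol; the neopentyl chloride, the silyl ether and the alkenes are inert at 0 °C.

Step 8
Reactants: 11 (2R,3S)-alcohol
Product: 12 (2R,3S)-2-(3-{[tert-butyl(dimethyl)silyl]oxy}prop-1-en-2-yl)-3-(chloromethyl)-3-methylpent-4-enal
Conditions: Dess–Martin periodinane, NaHCO3, CH2Cl2, 0 °C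
Reagents that add atoms: none
Why: Buffered Dess–Martin oxidation is non-enolising, so C5 should not epimerise and the alkene should not move into conjugation; 12 is used at once.

Step 9
Reactants: 12 (2R,3S)-aldehyde
Product: 13 bis(4-methoxybenzyl) acetal of 12
Conditions: 4-methoxybenzyl trimethylsilyl ether (2.5 equiv), TMSOTf (5 mol %), CH2Cl2, −78 °C; pyridine quench
Reagents that add atoms: 4-methoxybenzyl trimethylsilyl ether, COc1ccc(CO[Si](C)(C)C)cc1
Why: Noyori acetalisation at −78 °C masks the sensitive aldehyde without epimerisation; one PMB-oxy group leaves in step 13 and the other becomes the O6 protecting group.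

Step 10
Reactants: 14 2-bromoprop-2-en-1-ol
Product: 15 [(2-bromoprop-2-en-1-yl)oxy]triethylsilane
Conditions: Et3SiCl, imidazole, CH2Cl2, 0 °C
Reagents that add atoms: chlorotriethylsilane, CC[Si](Cl)(CC)CC
Why: Standard silylation; the triethylsilyl group is chosen so that O12 can later be addressed in the presence of the TBS ether at O15.

Step 11
Reactants: 15 bromoallyl silyl ether; 16 ethynylmagnesium bromide
Product: 17 triethyl[(2-methylidenebut-3-yn-1-yl)oxy]silane
Conditions: 16, ZnBr2, THF, 0 °C; then 15, Pd(PPh3)4 (3 mol %), rt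
Reagents that add atoms: none
Why: Negishi coupling of the 2-bromoalkene with ethynylzinc bromide gives the terminal enyne directly.

Step 12
Reactants: 17 silyloxymethyl enyne
Product: 18 (Z)-dienyl pinacol boronate
Conditions: pinacolborane, [Rh(cod)Cl]2 (1.5 mol %), P(iPr)3 (6 mol %), Et3N, cyclohexane, rt
Reagents that add atoms: pinacolborane, B1OC(C)(C)C(C)(C)O1
Why: Rhodium-catalysed trans-hydroboration of a terminal alkyne (through a rhodium vinylidene) delivers the (Z)-1-alkenylboronate and leaves the 1,1-disubstituted alkene alone.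

Step 13
Reactants: 13 chloro bis-PMB acetal; 18 (Z)-dienyl pinacol boronate
Product: 21 cyclohexyl pinacol boronate (8β-Bpin; 7β-side chain; 6β-OPMB), via alkyllithium 19 (not isolated), via boronate complex 20 (not isolated)
Conditions: Li, 4,4'-di-tert-butylbiphenyl (lithium di-tert-butylbiphenylide, 2.1 equiv), THF, −78 °C, 13 added to the reductant; 18, −78 → 0 °C; solvent switch to CH2Cl2; TMSOTf (1.3 equiv), 2,6-di-tert-butyl-4-methylpyridine, −78 → −40 °C; aq. NaHCO3
Reagents that add atoms: none
Why: Proposed new method: reductive lithiation of the neopentyl chloride gives 19, which adds to boron of 18 to give ate complex 20; TMSOTf ionises the acetal to a PMB-oxocarbenium ion at C6, the borate-activated C8=C7 bond attacks it through C7 (Prins-type), and the developing C8 cation next to the borate is quenched by 1,2-migration of C9 from boron to C8. The closest known reactions are the electrophile-induced 1,2-metallate rearrangements of alkenylboronate complexes (Zweifel-type three-component couplings with carbon electrophiles) and the 1,3-diol synthesis from lithium trialkylalkenylborates and aldehydes; new here is that the electrophile is tethered to the migrating group, so the shift closes a carbocycle. The cyclohexane closes as a formal (4+2) annulation: C6–C7 by 7-endo-trig attack within the borate-containing chain, C8–C9 by the ring-contracting shift from boron, both new bonds necessarily entering the same alkene face because the tether is only two atoms long. The (Z)-alkene geometry therefore becomes the cis relation of the C7 side chain and the C8–B bond, and a chair-like transition state with the (E)-oxocarbenium oxygen, the C5 side chain and the boronate equatorial and the C10 vinyl axial should set C6 and the sense relative to C5/C10, the alternatives suffering 1,3-diaxial Bpin/vinyl or methyl/side-chain clashes. The step needs ionisation of the acetal without O-silylation of the borate, and attack at C7 and not at diene terminus C13 or by the C4=C3 alkene; the seven-membered closure (against nine or four), the high nucleophilicity of the ate complex, the poorly participating silyl ether at O15 and the hindered base are meant to secure this. The low temperature and inverse addition keep the C9 radical from 1,2-vinyl shift before its second reduction.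

Step 14
Reactants: 21 cyclohexyl pinacol boronate
Product: 22 8β-cyclohexanol (6β-OPMB; O12-TES; O15-TBS)
Conditions: NaBO3·4H2O, THF/H2O, rt
Reagents that add atoms: sodium perborate, [Na+].[Na+].O[B-]1(O)OO[B-](O)(O)OO1
Why: Perborate oxidation of the secondary boronic ester goes with retention at C8 (1,2-shift from boron to oxygen) and is mild enough for the silyl and PMB ethers.

Step 15
Reactants: 23 methyl (4S)-2,2-dimethyl-1,3-dioxolane-4-carboxylate
Product: 24 (4S)-N-methoxy-N,2,2-trimethyl-1,3-dioxolane-4-carboxamide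
Conditions: MeNH(OMe)·HCl, iPrMgCl, THF, −20 °C
Reagents that add atoms: N,O-dimethylhydroxylamine hydrochloride, CNOC.Cl
Why: Weinreb amide formation from the ester with the chloromagnesium amide at low temperature should not epimerise the α-alkoxy centre.

Step 16
Reactants: 24 Weinreb amide
Product: 25 1-[(4S)-2,2-dimethyl-1,3-dioxolan-4-yl]ethan-1-one
Conditions: MeMgBr, THF, 0 °C; aq. NH4Cl
Reagents that add atoms: methylmagnesium bromide, C[Mg]Br
Why: Single Grignard addition through the stable magnesium chelate of the Weinreb amide gives the methyl ketone.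

Step 17
Reactants: 25 methyl ketone
Product: 27 1-[(4S)-2,2-dimethyl-1,3-dioxolan-4-yl]ethenyl trifluoromethanesulfonate, via potassium enolate 26 (not isolated)
Conditions: KN(SiMe3)2, THF, −78 °C; then PhNTf2, −78 → 0 °C
Reagents that add atoms: N-phenylbis(trifluoromethanesulfonimide), O=S(=O)(N(c1ccccc1)S(=O)(=O)C(F)(F)F)C(F)(F)F
Why: Kinetic deprotonation at the methyl group and O-triflation give the terminal enol triflate without touching the α-alkoxy stereocentre.

Step 18
Reactants: 27 enol triflate
Product: 28 methyl 2-[(4R)-2,2-dimethyl-1,3-dioxolan-4-yl]prop-2-enoate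
Conditions: Pd(OAc)2 (5 mol %), PPh3 (10 mol %), CO (1 atm), MeOH, Et3N, DMF, rt
Reagents that add atoms: carbon monoxide, [C-]#[O+]; methanol, CO
Why: Palladium-catalysed methoxycarbonylation of the enol triflate (oxidative addition, CO insertion, methanolysis) gives the 2-substituted acrylate; the descriptor changes to R only by priority.

Step 19
Reactants: 28 acrylate ester
Product: 29 2-[(4R)-2,2-dimethyl-1,3-dioxolan-4-yl]prop-2-enoic acid
Conditions: LiOH·H2O, THF/H2O, 0 °C; then 1 M HCl to pH 4
Reagents that add atoms: lithium hydroxide, [Li+].[OH-]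
Why: Mild saponification; the stereocentre is not α to the carbonyl and cannot epimerise.

Step 20
Reactants: 22 8β-cyclohexanol; 29 dioxolanyl acrylic acid
Product: 30 8-O-acyl ester (side-chain diol as acetonide)
Conditions: DCC, DMAP (0.2 equiv), CH2Cl2, 0 °C → rt
Reagents that add atoms: none
Why: Steglich esterification of the only free hydroxyl, the equatorial 8-OH, which the key step left distinct from the PMB-protected 6-OH.

Step 21
Reactants: 30 8-O-acyl ester
Product: 31 C12 enal
Conditions: (COCl)2, DMSO, CH2Cl2, −78 → −30 °C; then Et3N, −78 → 0 °C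
Reagents that add atoms: none
Why: Under Swern conditions a primary triethylsilyl ether is cleaved by the chlorosulfonium salt and oxidised in the same pot to the aldehyde, while the primary TBS ether, the PMB ether and the acetonide are inert.

Step 22
Reactants: 31 C12 enal
Product: 32 C12 acrylic acid (O6-PMB; O15-TBS; acetonide)
Conditions: NaClO2, NaH2PO4, 2-methylbut-2-ene, tBuOH/H2O, 0 °C → rt
Reagents that add atoms: sodium chlorite, [Na+].[O-]Cl=O
Why: Pinnick (Lindgren–Kraus) oxidation converts the enal to the acrylic acid without touching alkenes; O6 is still protected, so no lactone can form.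

Step 23
Reactants: 32 protected acrylic acid
Product: 33 6-O-PMB ether of the target
Conditions: AcOH/THF/H2O (3:1:1), 40 °C
Reagents that add atoms: none
Why: Aqueous acetic acid hydrolyses the primary allylic TBS ether and the terminal acetonide, while the PMB ether at O6 survives and keeps the C12 acid from lactonising under acid.

Step 24
Reactants: 33 6-O-PMB ether of the target
Product: 34 target hydroxy acid
Conditions: DDQ (1.5 equiv), CH2Cl2/pH 7 phosphate buffer (10:1), 0 °C
Reagents that add atoms: none
Why: Oxidative PMB cleavage (hydride abstraction, hydrolysis of the oxocarbenium ion) frees 6-OH under neutral conditions, under which the γ-hydroxy acid should not lactonise and the side-chain ester should not transacylate.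

Compound list
1 | 4-methoxy-2-methylidene-4-oxobutanoic acid (4-methyl hydrogen itaconate) | C=C(CC(=O)OC)C(=O)O | starting material
2 | mixed anhydride of 1 with isobutyl carbonic acid | C=C(CC(=O)OC)C(=O)OC(=O)OCC(C)C | intermediate
3 | methyl 3-(hydroxymethyl)but-3-enoate | C=C(CO)CC(=O)OC | intermediate
4 | methyl 3-{[(tert-butyldimethylsilyl)oxy]methyl}but-3-enoate | C=C(CO[Si](C)(C)C(C)(C)C)CC(=O)OC | intermediate
5 | 3-{[(tert-butyldimethylsilyl)oxy]methyl}but-3-enoic acid | C=C(CO[Si](C)(C)C(C)(C)C)CC(=O)O | intermediate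
6 | 2-ethenyl-2-methyloxirane (racemic) | C=CC1(C)CO1 | starting material
7 | (2E)-4-hydroxy-3-methylbut-2-en-1-yl 3-{[(tert-butyldimethylsilyl)oxy]methyl}but-3-enoate | C=C(CO[Si](C)(C)C(C)(C)C)CC(=O)OC/C=C(C)/CO | intermediate
8 | (2E)-4-chloro-3-methylbut-2-en-1-yl 3-{[(tert-butyldimethylsilyl)oxy]methyl}but-3-enoate | C=C(CO[Si](C)(C)C(C)(C)C)CC(=O)OC/C=C(C)/CCl | intermediate
9 | Z(O)-boron ketene acetal of 8 with the (4R,5R)-1,3-bis(arylsulfonyl)-4,5-diphenyl-1,3,2-diazaborolidin-2-yl group on oxygen | C=C(CO[Si](C)(C)C(C)(C)C)/C=C(\OB1N(S(=O)(=O)c2cc(cc(c2)C(F)(F)F)C(F)(F)F)[C@H](c2ccccc2)[C@@H](c2ccccc2)N1S(=O)(=O)c1cc(cc(c1)C(F)(F)F)C(F)(F)F)OC/C=C(C)/CCl | intermediate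
10 | (2R,3S)-2-(3-{[tert-butyl(dimethyl)silyl]oxy}prop-1-en-2-yl)-3-(chloromethyl)-3-methylpent-4-enoic acid | C=C[C@](C)(CCl)[C@@H](C(=C)CO[Si](C)(C)C(C)(C)C)C(=O)O | intermediate
11 | (2R,3S)-2-(3-{[tert-butyl(dimethyl)silyl]oxy}prop-1-en-2-yl)-3-(chloromethyl)-3-methylpent-4-en-1-ol | C=C[C@](C)(CCl)[C@@H](C(=C)CO[Si](C)(C)C(C)(C)C)CO | intermediate
12 | (2R,3S)-2-(3-{[tert-butyl(dimethyl)silyl]oxy}prop-1-en-2-yl)-3-(chloromethyl)-3-methylpent-4-enal | C=C[C@](C)(CCl)[C@@H](C(=C)CO[Si](C)(C)C(C)(C)C)C=O | intermediate
13 | (2R,3S)-3-(chloromethyl)-1,1-bis[(4-methoxybenzyl)oxy]-3-methyl-2-(3-{[tert-butyl(dimethyl)silyl]oxy}prop-1-en-2-yl)pent-4-ene | C=C[C@](C)(CCl)[C@@H](C(=C)CO[Si](C)(C)C(C)(C)C)C(OCc1ccc(OC)cc1)OCc1ccc(OC)cc1 | intermediate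
14 | 2-bromoprop-2-en-1-ol | C=C(Br)CO | starting material
15 | [(2-bromoprop-2-en-1-yl)oxy]triethylsilane | C=C(Br)CO[Si](CC)(CC)CC | intermediate
16 | ethynylmagnesium bromide | C#C[Mg]Br | starting material
17 | triethyl[(2-methylidenebut-3-yn-1-yl)oxy]silane | C#CC(=C)CO[Si](CC)(CC)CC | intermediate
18 | 4,4,5,5-tetramethyl-2-[(1Z)-3-{[(triethylsilyl)oxy]methyl}buta-1,3-dien-1-yl]-1,3,2-dioxaborolane | C=C(CO[Si](CC)(CC)CC)/C=C\B1OC(C)(C)C(C)(C)O1 | intermediate
19 | primary alkyllithium from 13 (C9–Li; C5 and C10 as in 13) | C=C[C@](C)(C[Li])[C@@H](C(=C)CO[Si](C)(C)C(C)(C)C)C(OCc1ccc(OC)cc1)OCc1ccc(OC)cc1 | intermediate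
20 | lithium boronate complex: pinacolato boron bearing C9 of 19 and the (Z)-dienyl group of 18 | [Li+].C=C[C@](C)(C[B-]1(/C=C\C(=C)CO[Si](CC)(CC)CC)OC(C)(C)C(C)(C)O1)[C@@H](C(=C)CO[Si](C)(C)C(C)(C)C)C(OCc1ccc(OC)cc1)OCc1ccc(OC)cc1 | intermediate
21 | cyclohexane with 8β-(pinacolboryl), 7β-[3-(triethylsilyloxy)prop-1-en-2-yl], 6β-(4-methoxybenzyloxy), 5α-[3-(tert-butyldimethylsilyloxy)prop-1-en-2-yl], 10β-methyl, 10α-vinyl | C=C[C@]1(C)C[C@@H](B2OC(C)(C)C(C)(C)O2)[C@@H](C(=C)CO[Si](CC)(CC)CC)[C@@H](OCc2ccc(OC)cc2)[C@@H]1C(=C)CO[Si](C)(C)C(C)(C)C | intermediate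
22 | 8β-alcohol corresponding to 21 (C8–OH in place of C8–B, same configuration) | C=C[C@]1(C)C[C@@H](O)[C@@H](C(=C)CO[Si](CC)(CC)CC)[C@@H](OCc2ccc(OC)cc2)[C@@H]1C(=C)CO[Si](C)(C)C(C)(C)C | intermediate
23 | methyl (4S)-2,2-dimethyl-1,3-dioxolane-4-carboxylate | COC(=O)[C@@H]1COC(C)(C)O1 | starting material
24 | (4S)-N-methoxy-N,2,2-trimethyl-1,3-dioxolane-4-carboxamide | CON(C)C(=O)[C@@H]1COC(C)(C)O1 | intermediate
25 | 1-[(4S)-2,2-dimethyl-1,3-dioxolan-4-yl]ethan-1-one | CC(=O)[C@@H]1COC(C)(C)O1 | intermediate
26 | potassium 1-[(4S)-2,2-dimethyl-1,3-dioxolan-4-yl]ethen-1-olate | [K+].C=C([O-])[C@@H]1COC(C)(C)O1 | intermediate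
27 | 1-[(4S)-2,2-dimethyl-1,3-dioxolan-4-yl]ethenyl trifluoromethanesulfonate | C=C(OS(=O)(=O)C(F)(F)F)[C@@H]1COC(C)(C)O1 | intermediate
28 | methyl 2-[(4R)-2,2-dimethyl-1,3-dioxolan-4-yl]prop-2-enoate | COC(=O)C(=C)[C@@H]1COC(C)(C)O1 | intermediate
29 | 2-[(4R)-2,2-dimethyl-1,3-dioxolan-4-yl]prop-2-enoic acid | OC(=O)C(=C)[C@@H]1COC(C)(C)O1 | intermediate
30 | 8-O-{2-[(4R)-2,2-dimethyl-1,3-dioxolan-4-yl]prop-2-enoyl} ester of 22 | C=C[C@]1(C)C[C@@H](OC(=O)C(=C)[C@@H]2COC(C)(C)O2)[C@@H](C(=C)CO[Si](CC)(CC)CC)[C@@H](OCc2ccc(OC)cc2)[C@@H]1C(=C)CO[Si](C)(C)C(C)(C)C | intermediate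
31 | aldehyde from 30 (C12 = CHO; 7β-(3-oxoprop-1-en-2-yl)) | C=C[C@]1(C)C[C@@H](OC(=O)C(=C)[C@@H]2COC(C)(C)O2)[C@@H](C(=C)C=O)[C@@H](OCc2ccc(OC)cc2)[C@@H]1C(=C)CO[Si](C)(C)C(C)(C)C | intermediate
32 | acrylic acid from 31 (C12 = CO2H; O6-PMB, O15-TBS, acetonide) | C=C[C@]1(C)C[C@@H](OC(=O)C(=C)[C@@H]2COC(C)(C)O2)[C@@H](C(=C)C(=O)O)[C@@H](OCc2ccc(OC)cc2)[C@@H]1C(=C)CO[Si](C)(C)C(C)(C)C | intermediate
33 | 6-O-(4-methoxybenzyl) ether of the target | C=C[C@]1(C)C[C@@H](OC(=O)C(=C)[C@@H](O)CO)[C@@H](C(=C)C(=O)O)[C@@H](OCc2ccc(OC)cc2)[C@@H]1C(=C)CO | intermediate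
34 | 2-[(1S,2S,3S,4S,6R)-6-{[(3R)-3,4-dihydroxy-2-methylidenebutanoyl]oxy}-4-ethenyl-2-hydroxy-3-(3-hydroxyprop-1-en-2-yl)-4-methylcyclohexyl]prop-2-enoic acid | C=C[C@]1(C)C[C@@H](OC(=O)C(=C)[C@@H](O)CO)[C@@H](C(=C)C(=O)O)[C@@H](O)[C@@H]1C(=C)CO | target

Total step count: 24. Longest linear sequence: 16 steps (steps 1–9, 13, 14, 20–24).

Steps most likely to fail

1. Step 13 (proposed new method). The borate may be O-silylated by TMSOTf, or ring closure may be slow, so that the ate complex is protonated or the oxocarbenium ion is captured elsewhere; facial control may also leak.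

2. Step 6. The boron enolate may form with the wrong geometry or be discriminated poorly by the ligand, and halide exchange at the allylic chloride may occur during the slow rearrangement. The fallback sets out from 8 and returns at 10. A classical Ireland–Claisen rearrangement (LiN(iPr)2 with Me3SiCl/Et3N present as internal quench, THF/DMPU, −78 °C → rt) would give racemic 10 of the same relative configuration through the Z(O)-silyl ketene acetal. Resolution by crystallisation of the 1-phenylethylammonium salt F1 (from the amine enantiomer that gives the less soluble salt with (2R,3S)-10) and acidification would return enantiopure 10.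

3. Step 4. The carboxylate may open the π-allyl complex at the tertiary terminus (1,2-adduct), or syn/anti π-allyl isomerisation may erode the E geometry that the Claisen step needs. The fallback sets out from 5 and returns at 8, bypassing 7. SeO2/tBuOOH oxidation of commercial prenyl acetate would give (2E)-4-hydroxy-3-methylbut-2-en-1-yl acetate F2, PPh3/hexachloroacetone would give the chloride F3, (iBu)2AlH at −78 °C would remove the acetate to give (2E)-4-chloro-3-methylbut-2-en-1-ol F4, and Steglich esterification of F4 with 5 (DCC, DMAP) would give 8.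

Further compounds
F1 | step 6 | 1-phenylethylammonium salt of 10 (configuration of the amine not encoded in the SMILES) | C=C[C@](C)(CCl)[C@@H](C(=C)CO[Si](C)(C)C(C)(C)C)C(=O)[O-].CC([NH3+])c1ccccc1
F2 | step 4 | (2E)-4-hydroxy-3-methylbut-2-en-1-yl acetate | CC(=O)OC/C=C(C)/CO
F3 | step 4 | (2E)-4-chloro-3-methylbut-2-en-1-yl acetate | CC(=O)OC/C=C(C)/CCl
F4 | step 4 | (2E)-4-chloro-3-methylbut-2-en-1-ol | OC/C=C(C)/CCl
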